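The earlier runs and the new flask are simulated from invented constants.

How far does the electrophile get in 10 d, and how much of the remaining nucleophile is still free then?

| setting | spring | flask |
|---|---|---|
| electrophile | 0.048 M | 0.048 M |
| nucleophile | 2 equiv | 2.00 equiv |
| free base | 0.50 equiv (fed, over 30 h) | 1.00 equiv (fed, over 30 h) |
| remark | run made earlier |  |
| time |  | 10 d |
spring run (percent of the electrophile charged)

| time / h | electrophile / % | target / % |
|---|---|---|
| 3.00 | 91.7 | 6.6 |
| 8.00 | 83.7 | 15.8 |
| 15.0 | 74.0 | 26.9 |
| 25.0 | 63.4 | 37.1 |

(scatter of a reading: 1 percentage point)
- part of the electrophile that has reacted at 10 d
- share of free nucleophile in free nucleophile and protonated nucleophile together, at 10 d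
- the earlier runs do not show how much of nucleophile is bound; that part of a forecast is a guess
- no earlier run changes the charge of free base; that part of a forecast is a guess

We build the flask up one process at a time, counting in fractions of the electrophile charged, which is the limiting reagent here. First comes the main step by itself, where each turnover uses one nucleophile. By the second-order law, the spring reading of 63.4% electrophile at 25.0 h gives a rate constant that carries the scatter of that reading, and taking it to the flask gives a conversion:

rate constant on the charge = 0.0101 h⁻¹

reacted at 10 d = 95.4%

Next comes the acid, since each turnover also sets free one acid, so conversion x means x of acid. We take the statistical case as the zero of the scale: no taker is preferred, and the acid spreads over nucleophile and free base by what is left of each.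

takers left = nucleophile charged + free base charged − x

free share = (takers left − x) / takers left

At our conversion this gives the statistical free share 53.4%.

Last comes the feed. Its 30 h is short against 10 d, so we count the free base as charged at once. A free share of 53.4% slows the main step, so we expect a conversion under 95.4% and a share somewhat over 53.4%.

The forecast gives 91% reacted and a free share of 40%, the latter by its own account “largely a guess and the range is wide”. Our share stands higher.

The flask gives 91.0% reacted and a free share of 56.2%.

    electrophile + nucleophile → acid set free + target (k = 0.235 M⁻¹ h⁻¹)
    nucleophile + acid set free ⇌ protonated nucleophile, settled at all times (K = 169 M⁻¹)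
    acid set free + free base ⇌ salt of the base (K = 100 M⁻¹, k = 22.0 M⁻¹ h⁻¹)
    nucleophile + acid set free ⇌ idle adduct, settled at all times (K = 11.0 M⁻¹)
    2 electrophile → self-condensation product (k = 0.00119 M⁻¹ h⁻¹)

Entered at that conversion, the statistical share moves from 53.4% to 56.4%, beside the 56.2% found. At 1.47 d in this flask, acid set free has a half-life of 0.74 h against free base (forward rate of that step alone), while electrophile has 2.1 d by the main step. At 10.0 d the flask also holds 0.00461 M acid set free and 0.00145 M idle adduct, which our count does not have.

In a neighbour flask with 0.500 equiv of nucleophile, the other charges as in the recipe, and 39.9% reacted, the same count, reading all that reacted as turnover, gives 63.8%. That flask computes to 62.2%.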